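**Plan**

- Atom labels: ring C1(OAng)–C2(OAng)–C3(Me, oxirane)–C4(oxirane CH)–C5H2–C6H; on C6 the side chain C7(=C14H2)–C8H(OAc)–CH2CH=CMe2.
- Cuts: the angelates, the C3–C4 oxirane and the C8–C9 bond go first; the carbocycle is then cut at C5–C6 and C2–C3 into a C5–C4–C3 β-ketoester 1,3-dianion (its ethyl group is C3 plus the methyl) and a C2–C1–C6 vinyl-oxirane aldehyde.
- Enabling feature: C6 is allylic to the exocyclic C7=C14 methylene and vicinal to the oxygen-bearing C1 and C2, so an oxirane across C1–C6 next to C7=C14, with C2 as CHO, is a 1,3-dielectrophile (aldehyde at C2; π-allyl at C6 that leaves its oxygen on C1).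
- Forward: Stille dienol, epoxy aldehyde, then a one-flask γ-aldol/Tsuji–Trost [3+3] annulation closes the only carbocycle and opens the helper oxirane; the ester activating group leaves as CO2, the C2 hydroxyl is re-set by epoxidation/Wharton transposition, and the C3–C4 oxirane is made in the penultimate step.
- Stereochemistry: one catalytic event (Sharpless epoxidation) sets C1 and the C6–O bond; double inversion at palladium relays it to C6; C2 (anti epoxidation of the enone) and C3/C4 (C1–OH-directed epoxidation) follow from the ring; C8 comes from catalyst-controlled allylboration.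

Key step: step 5

Assumption: compounds 1, 2 and 16 and the (S)-TRIP phosphoric acid are taken as purchasable; the aldol-derived centres at C2, C3 and C5 of 9–11 are carried as mixtures because step 6 removes all three.

**Step 1**
Reactants: 1 2-bromo-3,3-diethoxyprop-1-ene; 2 (E)-3-(tributylstannyl)prop-2-en-1-ol
Product: 3 (2E)-4-(diethoxymethyl)penta-2,4-dien-1-ol
Conditions: Pd(PPh3)4 (5 mol %), CuI (10 mol %), DMF, 50 °C
Reagents that add atoms: none
Why: Stille coupling of a 1-bromovinyl acetal with an (E)-alkenylstannane should proceed with retention of the alkene geometry and tolerate the free hydroxyl and the acetal.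

**Step 2**
Reactants: 3 (2E)-4-(diethoxymethyl)penta-2,4-dien-1-ol
Product: 4 [(2S,3S)-3-(3,3-diethoxyprop-1-en-2-yl)oxiran-2-yl]methanol
Conditions: Ti(OiPr)4 (10 mol %), L-(+)-diethyl tartrate (12 mol %), t-BuOOH, 4 Å MS, CH2Cl2, −20 °C
Reagents that add atoms: tert-butyl hydroperoxide, CC(C)(C)OO
Why: Sharpless asymmetric epoxidation acts only on the allylic-alcohol alkene of the dienol, and with the L-tartrate it should give the (2S,3S)-trans-epoxide, which sets C1 and the C6–O bond.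

**Step 3**
Reactants: 4 [(2S,3S)-3-(3,3-diethoxyprop-1-en-2-yl)oxiran-2-yl]methanol
Product: 5 (2R,3S)-3-(3,3-diethoxyprop-1-en-2-yl)oxirane-2-carbaldehyde
Conditions: Dess–Martin periodinane, NaHCO3, CH2Cl2, 0 to 23 °C
Reagents that add atoms: none
Why: Dess–Martin oxidation of the primary alcohol is mild enough for the vinyl oxirane and the acetal, and the oxirane-bound α-carbon cannot enolise, so C1 should not epimerise.

**Step 4**
Reactants: 6 methyl 3-oxopentanoate; 7 2-(trimethylsilyl)ethanol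
Product: 8 2-(trimethylsilyl)ethyl 3-oxopentanoate
Conditions: DMAP (20 mol %), toluene, reflux, 4 Å MS (removal of MeOH)
Reagents that add atoms: none
Why: Transesterification of a β-keto ester is easy on heating with an alcohol and DMAP, and it installs an ester that fluoride can later remove without acid or hydroxide.

**Step 5**
Reactants: 5 (2R,3S)-3-(3,3-diethoxyprop-1-en-2-yl)oxirane-2-carbaldehyde; 8 2-(trimethylsilyl)ethyl 3-oxopentanoate
Product: 10 2-(trimethylsilyl)ethyl (5R,6S)-6-(3,3-diethoxyprop-1-en-2-yl)-4,5-dihydroxy-3-methyl-2-oxocyclohexane-1-carboxylate (epimers at C1/C3/C4), via open-chain aldol adduct 9 (not isolated)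
Conditions: 8, NaH then n-BuLi, THF, 0 °C; 5, −78 °C; AcOH (2.1 equiv), −78 to 0 °C; then Pd(PPh3)4 (5 mol %), 23 °C
Reagents that add atoms: none
Why: The γ-carbon of the 1,3-dicarbonyl dianion of 8 adds to the non-enolisable aldehyde 5 (C3–C2 bond), acetic acid returns the neutral adduct 9, and zerovalent palladium then ionises the vinyl oxirane anti to the C6–O bond to a 2-substituted π-allyl complex whose C1 alkoxide deprotonates the tethered β-keto ester, so that C5 attacks C6 anti to palladium (C5–C6 bond). The closest known reaction types are the γ-selective aldol addition of acetoacetate dianions and the palladium-catalysed Tsuji–Trost cyclisation of β-keto esters onto tethered allylic ethers or vinyl oxiranes under neutral conditions, which gives 3-vinylcyclohexanones. The six-membered carbocycle closes by 6-exo attack on the proximal allyl terminus C6, whereas attack on the distal terminus C14 would need an eight-membered ring. C1 is carried over untouched from 5; C6 is set by double inversion (net retention), so the new C5–C6 bond takes the place of the oxirane C6–O bond and the trans-oxirane should give the C1 oxygen and the C7 side chain cis on the ring (O axial, side chain equatorial); C2, C3 and C5 form as mixtures that step 6 erases. The step needs C- rather than O-allylation, C6 rather than C14 attack and stereofidelity at C6; protonation of the C2 alkoxide before palladium is added, the ring size and the fast intramolecular capture of the π-allyl complex (before π–σ–π face exchange at its CH2 terminus) should secure them.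

**Step 6**
Reactants: 10 2-(trimethylsilyl)ethyl (5R,6S)-6-(3,3-diethoxyprop-1-en-2-yl)-4,5-dihydroxy-3-methyl-2-oxocyclohexane-1-carboxylate
Product: 12 (4S,5S)-5-(3,3-diethoxyprop-1-en-2-yl)-4-hydroxy-2-methylcyclohex-2-en-1-one, via β-hydroxy ketone 11 (not isolated)
Conditions: TBAF (3 equiv), THF, 0 to 23 °C; then DBU, 40 °C
Reagents that add atoms: none
Why: Fluoride cleaves the 2-(trimethylsilyl)ethyl ester to a β-keto carboxylate that should lose CO2, and DBU then dehydrates the β-hydroxy ketone by E1cB elimination to the conjugated enone, which removes the three undefined centres.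

**Step 7**
Reactants: 12 (4S,5S)-5-(3,3-diethoxyprop-1-en-2-yl)-4-hydroxy-2-methylcyclohex-2-en-1-one
Product: 13 (4S,5S)-4-[(tert-butyldimethylsilyl)oxy]-5-(3,3-diethoxyprop-1-en-2-yl)-2-methylcyclohex-2-en-1-one
Conditions: TBSCl, imidazole, DMF, 40 °C
Reagents that add atoms: tert-butyldimethylsilyl chloride, CC(C)(C)[Si](C)(C)Cl
Why: Silylation of the secondary alcohol under non-acidic conditions spares the acetal and places a bulky pseudoaxial group on C1 that shields one face of the enone.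

**Step 8**
Reactants: 13 (4S,5S)-4-[(tert-butyldimethylsilyl)oxy]-5-(3,3-diethoxyprop-1-en-2-yl)-2-methylcyclohex-2-en-1-one
Product: 14 (1S,4S,5R,6S)-5-[(tert-butyldimethylsilyl)oxy]-4-(3,3-diethoxyprop-1-en-2-yl)-1-methyl-7-oxabicyclo[4.1.0]heptan-2-one
Conditions: 30% aq H2O2, NaOH (cat.), MeOH, 0 °C
Reagents that add atoms: hydrogen peroxide, OO
Why: In this Weitz–Scheffer epoxidation the hydroperoxide anion should add to the enone β-carbon C2 anti to the pseudoaxial γ-silyloxy group, so the C2–O bond ends up trans to the C1 oxygen, and only the enone alkene is electrophilic enough to react.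

**Step 9**
Reactants: 14 (1S,4S,5R,6S)-5-[(tert-butyldimethylsilyl)oxy]-4-(3,3-diethoxyprop-1-en-2-yl)-1-methyl-7-oxabicyclo[4.1.0]heptan-2-one
Product: 15 (1R,5S,6R)-6-[(tert-butyldimethylsilyl)oxy]-5-(3,3-diethoxyprop-1-en-2-yl)-2-methylcyclohex-2-en-1-ol
Conditions: N2H4·H2O, AcOH, EtOH, 0 to 23 °C
Reagents that add atoms: none
Why: Wharton transposition of the epoxy ketone hydrazone should expel N2, leave the C2–O bond (and its configuration) intact and place the alkene at C3=C4.

**Step 10**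
Reactants: 15 (1R,5S,6R)-6-[(tert-butyldimethylsilyl)oxy]-5-(3,3-diethoxyprop-1-en-2-yl)-2-methylcyclohex-2-en-1-ol; 16 angelic anhydride [(2Z)-2-methylbut-2-enoic anhydride]
Product: 17 (1R,5S,6R)-6-[(tert-butyldimethylsilyl)oxy]-5-(3,3-diethoxyprop-1-en-2-yl)-2-methylcyclohex-2-en-1-yl (2Z)-2-methylbut-2-enoate
Conditions: LiN(SiMe3)2, THF, −78 °C; then 16, −78 to 0 °C
Reagents that add atoms: none
Why: O-acylation of the lithium alkoxide with the anhydride at low temperature avoids the nucleophilic catalysts that isomerise angelates to tiglates.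

**Step 11**
Reactants: 17 (1R,5S,6R)-6-[(tert-butyldimethylsilyl)oxy]-5-(3,3-diethoxyprop-1-en-2-yl)-2-methylcyclohex-2-en-1-yl (2Z)-2-methylbut-2-enoate
Product: 18 (1R,5S,6R)-6-[(tert-butyldimethylsilyl)oxy]-2-methyl-5-(3-oxoprop-1-en-2-yl)cyclohex-2-en-1-yl (2Z)-2-methylbut-2-enoate
Conditions: PPTS (cat.), acetone–H2O (10:1), 23 °C
Reagents that add atoms: water, O
Why: Acetal hydrolysis of the allylic diethyl acetal is fast under mild acid that should leave the silyl ether and the allylic ester untouched, and the silylated C1 oxygen cannot form a lactol with the new aldehyde.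

**Step 12**
Reactants: 18 (1R,5S,6R)-6-[(tert-butyldimethylsilyl)oxy]-2-methyl-5-(3-oxoprop-1-en-2-yl)cyclohex-2-en-1-yl (2Z)-2-methylbut-2-enoate
Product: 19 (1R,5S,6R)-6-[(tert-butyldimethylsilyl)oxy]-5-[(3S)-3-hydroxyhexa-1,5-dien-2-yl]-2-methylcyclohex-2-en-1-yl (2Z)-2-methylbut-2-enoate
Conditions: allylB(pin), (S)-TRIP phosphoric acid (5 mol %), 4 Å MS, toluene, −30 °C
Reagents that add atoms: allylboronic acid pinacol ester, C=CCB1OC(C)(C)C(C)(C)O1
Why: Chiral phosphoric acid-catalysed allylboration through a closed six-membered transition state sets C8 under catalyst control, using the antipode that turns benzaldehyde into (S)-1-phenylbut-3-en-1-ol, since the remote ring centres give little bias.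

**Step 13**
Reactants: 19 (1R,5S,6R)-6-[(tert-butyldimethylsilyl)oxy]-5-[(3S)-3-hydroxyhexa-1,5-dien-2-yl]-2-methylcyclohex-2-en-1-yl (2Z)-2-methylbut-2-enoate
Product: 20 (1R,5S,6R)-5-[(3S)-3-(acetyloxy)hexa-1,5-dien-2-yl]-6-[(tert-butyldimethylsilyl)oxy]-2-methylcyclohex-2-en-1-yl (2Z)-2-methylbut-2-enoate
Conditions: Ac2O, pyridine, DMAP (cat.), CH2Cl2, 0 °C
Reagents that add atoms: acetic anhydride, CC(=O)OC(C)=O
Why: Acetylation of the only free hydroxyl is a routine acylation that does not touch the already formed angelate.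

**Step 14**
Reactants: 20 (1R,5S,6R)-5-[(3S)-3-(acetyloxy)hexa-1,5-dien-2-yl]-6-[(tert-butyldimethylsilyl)oxy]-2-methylcyclohex-2-en-1-yl (2Z)-2-methylbut-2-enoate
Product: 21 (1R,5S,6R)-5-[(3S)-3-(acetyloxy)-6-methylhepta-1,5-dien-2-yl]-6-[(tert-butyldimethylsilyl)oxy]-2-methylcyclohex-2-en-1-yl (2Z)-2-methylbut-2-enoate
Conditions: second-generation Grubbs catalyst (5 mol %), 2-methylbut-2-ene/CH2Cl2, 40 °C
Reagents that add atoms: 2-methylbut-2-ene, CC=C(C)C
Why: Olefin cross-metathesis with excess 2-methylbut-2-ene should convert only the monosubstituted terminal alkene into the prenyl group, because the 1,1-disubstituted, ring trisubstituted and angelate alkenes are far less reactive.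

**Step 15**
Reactants: 21 (1R,5S,6R)-5-[(3S)-3-(acetyloxy)-6-methylhepta-1,5-dien-2-yl]-6-[(tert-butyldimethylsilyl)oxy]-2-methylcyclohex-2-en-1-yl (2Z)-2-methylbut-2-enoate
Product: 22 (1R,5S,6R)-5-[(3S)-3-(acetyloxy)-6-methylhepta-1,5-dien-2-yl]-6-hydroxy-2-methylcyclohex-2-en-1-yl (2Z)-2-methylbut-2-enoate
Conditions: HF·pyridine, pyridine, THF, 0 to 23 °C
Reagents that add atoms: none
Why: Buffered fluoride desilylation frees the C1 hydroxyl without generating an alkoxide, so acyl migration from C2 or C8 should not occur.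

**Step 16**
Reactants: 22 (1R,5S,6R)-5-[(3S)-3-(acetyloxy)-6-methylhepta-1,5-dien-2-yl]-6-hydroxy-2-methylcyclohex-2-en-1-yl (2Z)-2-methylbut-2-enoate
Product: 23 (1S,2S,3R,4S,6S)-4-[(3S)-3-(acetyloxy)-6-methylhepta-1,5-dien-2-yl]-3-hydroxy-1-methyl-7-oxabicyclo[4.1.0]heptan-2-yl (2Z)-2-methylbut-2-enoate
Conditions: VO(acac)2 (5 mol %), t-BuOOH, CH2Cl2, 0 to 23 °C
Reagents that add atoms: tert-butyl hydroperoxide, CC(C)(C)OO
Why: In this hydroxyl-directed epoxidation the axial homoallylic C1–OH (cyclohex-3-enol arrangement, held by allylic strain between the C3 methyl and the pseudoaxial C2 ester) should deliver oxygen to the C3=C4 face syn to C1–O and anti to the C2 ester, which sets C3 and C4 and leaves the undirected prenyl alkene alone.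

**Step 17**
Reactants: 23 (1S,2S,3R,4S,6S)-4-[(3S)-3-(acetyloxy)-6-methylhepta-1,5-dien-2-yl]-3-hydroxy-1-methyl-7-oxabicyclo[4.1.0]heptan-2-yl (2Z)-2-methylbut-2-enoate; 16 angelic anhydride
Product: 24 (1S,2S,3R,4S,6S)-4-[(3S)-3-(acetyloxy)-6-methylhepta-1,5-dien-2-yl]-1-methyl-7-oxabicyclo[4.1.0]heptane-2,3-diyl bis[(2Z)-2-methylbut-2-enoate]
Conditions: LiN(SiMe3)2, THF, −78 °C; then 16, −78 to −20 °C
Reagents that add atoms: none
Why: Low-temperature acylation of the lithium alkoxide with the anhydride should esterify the hindered axial C1 hydroxyl without angelate isomerisation, and a C2-to-C1 acyl shift would be harmless because both esters are the same.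

**Compound list**

1 | 2-bromo-3,3-diethoxyprop-1-ene | C=C(Br)C(OCC)OCC | starting material
2 | (E)-3-(tributylstannyl)prop-2-en-1-ol | OC/C=C/[Sn](CCCC)(CCCC)CCCC | starting material
3 | (2E)-4-(diethoxymethyl)penta-2,4-dien-1-ol | OC/C=C/C(=C)C(OCC)OCC | intermediate
4 | [(2S,3S)-3-(3,3-diethoxyprop-1-en-2-yl)oxiran-2-yl]methanol | OC[C@@H]1O[C@H]1C(=C)C(OCC)OCC | intermediate
5 | (2R,3S)-3-(3,3-diethoxyprop-1-en-2-yl)oxirane-2-carbaldehyde | O=C[C@@H]1O[C@H]1C(=C)C(OCC)OCC | intermediate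
6 | methyl 3-oxopentanoate | CCC(=O)CC(=O)OC | starting material
7 | 2-(trimethylsilyl)ethanol | C[Si](C)(C)CCO | starting material
8 | 2-(trimethylsilyl)ethyl 3-oxopentanoate | CCC(=O)CC(=O)OCC[Si](C)(C)C | intermediate
9 | 2-(trimethylsilyl)ethyl 5-[(2S,3S)-3-(3,3-diethoxyprop-1-en-2-yl)oxiran-2-yl]-5-hydroxy-4-methyl-3-oxopentanoate (epimers at C4/C5; not isolated) | C[Si](C)(C)CCOC(=O)CC(=O)C(C)C(O)[C@@H]1O[C@H]1C(=C)C(OCC)OCC | intermediate
10 | 2-(trimethylsilyl)ethyl (5R,6S)-6-(3,3-diethoxyprop-1-en-2-yl)-4,5-dihydroxy-3-methyl-2-oxocyclohexane-1-carboxylate (epimers at C1/C3/C4) | C=C(C(OCC)OCC)[C@@H]1C(C(=O)OCC[Si](C)(C)C)C(=O)C(C)C(O)[C@@H]1O | intermediate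
11 | (4R,5S)-5-(3,3-diethoxyprop-1-en-2-yl)-3,4-dihydroxy-2-methylcyclohexan-1-one (epimers at C2/C3; not isolated) | C=C(C(OCC)OCC)[C@@H]1CC(=O)C(C)C(O)[C@@H]1O | intermediate
12 | (4S,5S)-5-(3,3-diethoxyprop-1-en-2-yl)-4-hydroxy-2-methylcyclohex-2-en-1-one | C=C(C(OCC)OCC)[C@@H]1CC(=O)C(C)=C[C@@H]1O | intermediate
13 | (4S,5S)-4-[(tert-butyldimethylsilyl)oxy]-5-(3,3-diethoxyprop-1-en-2-yl)-2-methylcyclohex-2-en-1-one | C=C(C(OCC)OCC)[C@@H]1CC(=O)C(C)=C[C@@H]1O[Si](C)(C)C(C)(C)C | intermediate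
14 | (1S,4S,5R,6S)-5-[(tert-butyldimethylsilyl)oxy]-4-(3,3-diethoxyprop-1-en-2-yl)-1-methyl-7-oxabicyclo[4.1.0]heptan-2-one | C=C(C(OCC)OCC)[C@@H]1CC(=O)[C@@]2(C)O[C@H]2[C@@H]1O[Si](C)(C)C(C)(C)C | intermediate
15 | (1R,5S,6R)-6-[(tert-butyldimethylsilyl)oxy]-5-(3,3-diethoxyprop-1-en-2-yl)-2-methylcyclohex-2-en-1-ol | C=C(C(OCC)OCC)[C@@H]1CC=C(C)[C@@H](O)[C@@H]1O[Si](C)(C)C(C)(C)C | intermediate
16 | angelic anhydride [(2Z)-2-methylbut-2-enoic anhydride] | C/C=C(/C)C(=O)OC(=O)/C(C)=C\C | starting material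
17 | (1R,5S,6R)-6-[(tert-butyldimethylsilyl)oxy]-5-(3,3-diethoxyprop-1-en-2-yl)-2-methylcyclohex-2-en-1-yl (2Z)-2-methylbut-2-enoate | C=C(C(OCC)OCC)[C@@H]1CC=C(C)[C@@H](OC(=O)/C(C)=C\C)[C@@H]1O[Si](C)(C)C(C)(C)C | intermediate
18 | (1R,5S,6R)-6-[(tert-butyldimethylsilyl)oxy]-2-methyl-5-(3-oxoprop-1-en-2-yl)cyclohex-2-en-1-yl (2Z)-2-methylbut-2-enoate | C=C(C=O)[C@@H]1CC=C(C)[C@@H](OC(=O)/C(C)=C\C)[C@@H]1O[Si](C)(C)C(C)(C)C | intermediate
19 | (1R,5S,6R)-6-[(tert-butyldimethylsilyl)oxy]-5-[(3S)-3-hydroxyhexa-1,5-dien-2-yl]-2-methylcyclohex-2-en-1-yl (2Z)-2-methylbut-2-enoate | C=CC[C@H](O)C(=C)[C@@H]1CC=C(C)[C@@H](OC(=O)/C(C)=C\C)[C@@H]1O[Si](C)(C)C(C)(C)C | intermediate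
20 | (1R,5S,6R)-5-[(3S)-3-(acetyloxy)hexa-1,5-dien-2-yl]-6-[(tert-butyldimethylsilyl)oxy]-2-methylcyclohex-2-en-1-yl (2Z)-2-methylbut-2-enoate | C=CC[C@H](OC(C)=O)C(=C)[C@@H]1CC=C(C)[C@@H](OC(=O)/C(C)=C\C)[C@@H]1O[Si](C)(C)C(C)(C)C | intermediate
21 | (1R,5S,6R)-5-[(3S)-3-(acetyloxy)-6-methylhepta-1,5-dien-2-yl]-6-[(tert-butyldimethylsilyl)oxy]-2-methylcyclohex-2-en-1-yl (2Z)-2-methylbut-2-enoate | CC(C)=CC[C@H](OC(C)=O)C(=C)[C@@H]1CC=C(C)[C@@H](OC(=O)/C(C)=C\C)[C@@H]1O[Si](C)(C)C(C)(C)C | intermediate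
22 | (1R,5S,6R)-5-[(3S)-3-(acetyloxy)-6-methylhepta-1,5-dien-2-yl]-6-hydroxy-2-methylcyclohex-2-en-1-yl (2Z)-2-methylbut-2-enoate | CC(C)=CC[C@H](OC(C)=O)C(=C)[C@@H]1CC=C(C)[C@@H](OC(=O)/C(C)=C\C)[C@@H]1O | intermediate
23 | (1S,2S,3R,4S,6S)-4-[(3S)-3-(acetyloxy)-6-methylhepta-1,5-dien-2-yl]-3-hydroxy-1-methyl-7-oxabicyclo[4.1.0]heptan-2-yl (2Z)-2-methylbut-2-enoate | CC(C)=CC[C@H](OC(C)=O)C(=C)[C@@H]1C[C@@H]2O[C@]2(C)[C@@H](OC(=O)/C(C)=C\C)[C@@H]1O | intermediate
24 | (1S,2S,3R,4S,6S)-4-[(3S)-3-(acetyloxy)-6-methylhepta-1,5-dien-2-yl]-1-methyl-7-oxabicyclo[4.1.0]heptane-2,3-diyl bis[(2Z)-2-methylbut-2-enoate] | C=C([C@H](CC=C(C)C)OC(C)=O)[C@@H]1C[C@@H]2O[C@]2(C)[C@@H](OC(=O)/C(C)=C\C)[C@@H]1OC(=O)/C(C)=C\C | target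

**Step count**

Total: 17 steps. Longest linear sequence: 16 steps (steps 1–3 and 5–17; step 4 prepares the second fragment).

**Steps most likely to fail**

Step 5. The risks are loss of stereofidelity at C6 (face exchange of the π-allyl intermediate at its CH2 terminus before ring closure), O-allylation by the C2 or C1 oxygen, and retro-aldol cleavage while the mixture warms. The fallback is a stepwise, ligand-controlled version. It sets out from 9, now isolated after the aldol addition by aqueous work-up. The C2 hydroxyl would be capped with triethylsilyl chloride and imidazole to give 2-(trimethylsilyl)ethyl 5-[(2R,3S)-3-(3,3-diethoxyprop-1-en-2-yl)oxiran-2-yl]-4-methyl-3-oxo-5-[(triethylsilyl)oxy]pentanoate F1. This would be cyclised with Pd2(dba)3 and the matched antipode of N,N′-(cyclohexane-1,2-diyl)bis[2-(diphenylphosphanyl)benzamide], so that the ligand rather than the substrate fixes the face of the π-allyl unit. The product would be 2-(trimethylsilyl)ethyl (5R,6S)-6-(3,3-diethoxyprop-1-en-2-yl)-5-hydroxy-3-methyl-2-oxo-4-[(triethylsilyl)oxy]cyclohexane-1-carboxylate F2. Treatment of F2 with TBAF and then DBU (loss of both silyl groups, CO2 and water) comes back to the route at 12.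

Step 6. The risks are retro-aldol opening of the ring instead of dehydration, and base-induced isomerisation of the γ-hydroxy enone. The fallback activates the aldol hydroxyl instead of eliminating it directly. It sets out from 11, isolated after the fluoride stage. Acetic anhydride, triethylamine and DMAP would give (1R,6S)-6-(3,3-diethoxyprop-1-en-2-yl)-3-methyl-4-oxocyclohexane-1,2-diyl diacetate F3. Its β-acetoxy ketone should eliminate acetic acid with DBU at room temperature to give (1S,6S)-6-(3,3-diethoxyprop-1-en-2-yl)-3-methyl-4-oxocyclohex-2-en-1-yl acetate F4. Methanolysis of F4 with K2CO3 in methanol comes back to the route at 12.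

Step 16. The risks are competing directed epoxidation of the C7=C14 alkene, which is also homoallylic to the C1 hydroxyl, and imperfect facial selectivity. The fallback epoxidises before the prenyl alkene exists, so that a peracid can choose by alkene substitution. It sets out from 20. Desilylation with HF·pyridine would give (1R,5S,6R)-5-[(3S)-3-(acetyloxy)hexa-1,5-dien-2-yl]-6-hydroxy-2-methylcyclohex-2-en-1-yl (2Z)-2-methylbut-2-enoate F5. 3-Chloroperoxybenzoic acid with NaHCO3 should attack only the trisubstituted ring alkene, syn to the hydrogen-bonding C1 hydroxyl and anti to the C2 ester, to give (1S,2S,3R,4S,6S)-4-[(3S)-3-(acetyloxy)hexa-1,5-dien-2-yl]-3-hydroxy-1-methyl-7-oxabicyclo[4.1.0]heptan-2-yl (2Z)-2-methylbut-2-enoate F6. Acylation with LiN(SiMe3)2 and 16 would give (1S,2S,3R,4S,6S)-4-[(3S)-3-(acetyloxy)hexa-1,5-dien-2-yl]-1-methyl-7-oxabicyclo[4.1.0]heptane-2,3-diyl bis[(2Z)-2-methylbut-2-enoate] F7. Cross-metathesis of F7 with 2-methylbut-2-ene and the second-generation Grubbs catalyst comes back to the route at 24.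

**Further compounds**

F1 | step 5 | 2-(trimethylsilyl)ethyl 5-[(2R,3S)-3-(3,3-diethoxyprop-1-en-2-yl)oxiran-2-yl]-4-methyl-3-oxo-5-[(triethylsilyl)oxy]pentanoate (epimers at C4/C5) | C[Si](C)(C)CCOC(=O)CC(=O)C(C)C(O[Si](CC)(CC)CC)[C@@H]1O[C@H]1C(=C)C(OCC)OCC
F2 | step 5 | 2-(trimethylsilyl)ethyl (5R,6S)-6-(3,3-diethoxyprop-1-en-2-yl)-5-hydroxy-3-methyl-2-oxo-4-[(triethylsilyl)oxy]cyclohexane-1-carboxylate (epimers at C1/C3/C4) | C=C(C(OCC)OCC)[C@@H]1C(C(=O)OCC[Si](C)(C)C)C(=O)C(C)C(O[Si](CC)(CC)CC)[C@@H]1O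
F3 | step 6 | (1R,6S)-6-(3,3-diethoxyprop-1-en-2-yl)-3-methyl-4-oxocyclohexane-1,2-diyl diacetate (epimers at C2/C3) | C=C(C(OCC)OCC)[C@@H]1CC(=O)C(C)C(OC(C)=O)[C@@H]1OC(C)=O
F4 | step 6 | (1S,6S)-6-(3,3-diethoxyprop-1-en-2-yl)-3-methyl-4-oxocyclohex-2-en-1-yl acetate | C=C(C(OCC)OCC)[C@@H]1CC(=O)C(C)=C[C@@H]1OC(C)=O
F5 | step 16 | (1R,5S,6R)-5-[(3S)-3-(acetyloxy)hexa-1,5-dien-2-yl]-6-hydroxy-2-methylcyclohex-2-en-1-yl (2Z)-2-methylbut-2-enoate | C=CC[C@H](OC(C)=O)C(=C)[C@@H]1CC=C(C)[C@@H](OC(=O)/C(C)=C\C)[C@@H]1O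
F6 | step 16 | (1S,2S,3R,4S,6S)-4-[(3S)-3-(acetyloxy)hexa-1,5-dien-2-yl]-3-hydroxy-1-methyl-7-oxabicyclo[4.1.0]heptan-2-yl (2Z)-2-methylbut-2-enoate | C=CC[C@H](OC(C)=O)C(=C)[C@@H]1C[C@@H]2O[C@]2(C)[C@@H](OC(=O)/C(C)=C\C)[C@@H]1O
F7 | step 16 | (1S,2S,3R,4S,6S)-4-[(3S)-3-(acetyloxy)hexa-1,5-dien-2-yl]-1-methyl-7-oxabicyclo[4.1.0]heptane-2,3-diyl bis[(2Z)-2-methylbut-2-enoate] | C=CC[C@H](OC(C)=O)C(=C)[C@@H]1C[C@@H]2O[C@]2(C)[C@@H](OC(=O)/C(C)=C\C)[C@@H]1OC(=O)/C(C)=C\C
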